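## Analysis of the target

The target (20) is an isoflavan quinone: a 6,7-dimethoxychroman (benzo ring A fused to pyran ring C, with the atoms O1, C2, C3, C4, C4a, C5 to C8 and C8a) carries at C3 a 2,3-dimethoxy-1,4-benzoquinone (ring B) bound through its C5. C3 is the only stereocentre; with the priorities C2 > quinone carbon > C4 > H it is S, and as there is no second centre the problem is one of absolute control alone. C3 is tertiary and flanked by two methylene groups, so nothing in the finished ring C can direct its formation; it has to be set in a precursor in which one neighbour is still a functional group. The quinone is the sensitive part: it is electrophilic and redox-active, and the C3–H bond is γ to a quinone carbonyl, so base would racemise C3 through the quinone methide tautomer; the quinone therefore has to appear last and near neutrality. Ring A is a 1,2,4-trioxygenated benzene and is itself easily oxidised, so the final oxidation has to tell ring B from ring A. The strategy rests on the substitution pattern of ring A: O1 on C8a is para to the methoxy group on C6, the second methoxy group is on C7, C5 and C8 carry hydrogen, and C4a carries the C4 chain ortho to C8a. A chromium carbene benzannulation delivers exactly this pattern when C8a comes from a carbonyl ligand, C6 from a methoxycarbene carbon, C7 and C8 from a 1-methoxyvinyl group and C4a and C5 from a terminal alkyne.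

## Retrosynthetic reasoning

**Quinone 20 to phenol 19 and its acetal 18.** The last bonds made are the two C=O bonds of ring B. Taking them back to one phenolic oxygen gives the 5-substituted 2,3-dimethoxyphenol 19, whose unsubstituted para carbon becomes the second carbonyl. A phenol-selective radical oxidant is preferred to oxidative demethylation of a trimethoxyarene, because ring A has no free hydroxyl and is then left alone. Phenol 19 is carried as its methoxymethyl ether 18, so the forward steps are an acid cleavage and one buffered oxidation.

**Chroman 18 to diol 17 and silyl ether 16.** Ring C is opened at O1–C2. This is the one bond of the pyran ring that forms by simple substitution at a primary carbon, and C3 is one atom away from the reacting centre. Diol 17 closes by a Mitsunobu reaction (6-exo-tet). It comes from 16 by desilylation; the silyl group only keeps the primary oxygen out of the benzannulation.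

**Phenol 16 to alkyne 9 and carbene complex 14 (key disconnection).** Ring A is taken apart completely by cutting C5–C6, C4a–C8a and C8–C8a. This returns the terminal alkyne 9 (C4a, C5), the carbene carbon and 1-methoxyvinyl group of 14 (C6, C7, C8) and one carbonyl ligand of 14 (C8a with O1). Cutting here, instead of joining two preformed arenes, lets the stereocentre be installed in a small aliphatic fragment and places the phenol oxygen exactly where ring C must close. The forward reaction has to insert the alkyne with its substituted carbon next to the carbonyl-derived carbon and has to end in the phenol, not in a five-membered ring.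

**Complex 14 to enol ether 10 and Cr(CO)6 11.** The Cr=C and O–CH3 bonds are cut. Vinyllithium 12, from deprotonation of 10, adds to a carbonyl ligand of 11, and acyl chromate 13 is O-methylated. This is one flask with no stereochemistry.

**Alkyne 9 to lactone 5.** The terminal alkyne carbon is removed. Alkynol 8, the precursor of 9, is the one-carbon homologue of hydroxy aldehyde 7, which exists as lactol 6, the half-reduced form of γ-lactone 5. In 5 the future C3 is β to a carbonyl group, where a conjugate addition creates a stereocentre, and it is α to none, so it cannot epimerise later.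

**Lactone 5 to boronate 3 and butenolide 4.** The bond between ring B and C3 is cut. Forward, a rhodium catalyst with a chiral bisphosphine adds the aryl group of 3 to the β-carbon of 4 and sets C3. This is catalytic, shorter than alkylating an arylacetic acid derivative, and gives a centre that is not acidic.

**Boronate 3 to 2 and 1.** The C–B bond is cut to C–H. In 2 the carbon meta to the protected hydroxyl is the only one without an ortho neighbour, which is the selection rule of iridium-catalysed borylation and the opposite of electrophilic substitution. Compound 2 is the methoxymethyl ether of commercial phenol 1.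

## Alternatives that were turned down

Alternative 1: the bond between the chroman and ring B (C3–C1') is cut, and a temporary C4–O bond is accepted.
- Forward key step: the C3=C4 double bond of 6,7-dimethoxy-2H-chromene A2 adds with its C3 end to the unsubstituted ring carbon of 2,3-dimethoxy-1,4-benzoquinone A3, which is activated on a chiral Lewis acid of the TiCl2(OR)2 type (tetravalent titanium) carrying a tartrate-derived diol. The benzylic cation left at C4 is captured by the neighbouring quinone oxygen, and aromatisation gives cis-8-hydroxy-2,3,9,10-tetramethoxypterocarpan A1. Hydrogenolysis of the benzylic C–O bond of A1 would give the hydroquinone 2-[(3S)-6,7-dimethoxy-3,4-dihydro-2H-chromen-3-yl]-5,6-dimethoxybenzene-1,4-diol A4, and mild oxidation of A4 gives the target.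
- For: about three steps from A2 and A3. A3 is symmetric, so no regiochemical question arises. The last oxidation is that of the hydroquinone A4, which is milder than a phenol oxidation. On step count and on the endgame this alternative is clearly stronger than the chosen route.
- Against: the chiral titanium complex is needed in stoichiometric amount. Enantiocontrol at C3 rests on two-point binding of A3 and on a stepwise cationic path that can leak into [2+2] cyclobutane adducts. The acid-sensitive, enol-ether-like A2 can oligomerise on the Lewis acid. The C4 centre of A1 is made only to be destroyed.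
- Comparison: the chosen route is about three times as long. In return it sets C3 by a catalytic step of predictable sense at a position that is never re-exposed, and it builds ring A with its oxygens fixed by the reagents, not by the reactivity of a quinone.

Alternative 2: ring C is cut at C3–C4 and at O1–C2.
- Forward key step: a chiral phosphoric acid dehydrates 2-(hydroxymethyl)-4,5-dimethoxyphenol A6 to its o-quinone methide, which is trapped within the chiral ion pair in an inverse-demand hetero-Diels–Alder reaction by benzyl N-[(E)-2-(3-benzyloxy-4,5-dimethoxyphenyl)ethenyl]carbamate A7. The cycloadduct is benzyl N-[trans-3-(3-benzyloxy-4,5-dimethoxyphenyl)-6,7-dimethoxychroman-2-yl]carbamate A5. From A5 the C2 nitrogen has to be removed by ionic reduction, the benzyl ether cleaved and the phenol oxidised.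
- For: the pyran ring and C3 are made in one catalytic, convergent step, and ring A comes from the simple arene A6 with O1 in place. In convergence this alternative is equal to or better than the chosen route.
- Against: the C2 carbamate of A5 is a substituent that the target does not have. Its removal passes through a 2-oxocarbenium ion next to C3, and loss of the C3 proton there gives a chromene and erases the stereocentre. An o-quinone methide without a substituent on the methide carbon is very reactive, so an uncatalysed background reaction is likely. A7 needs several steps of its own, so the total length is not shorter.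
- Comparison: in the chosen route C3 never sits next to a cationic or acidic carbon after it is made.

Alternative 3: the O1–C2 and C3–H bonds are cut.
- Forward key step: an excited acridinium photocatalyst oxidises the 1,1-disubstituted alkene of 2-{2-[3,4-dimethoxy-5-(methoxymethoxy)phenyl]prop-2-en-1-yl}-4,5-dimethoxyphenol A9 to its radical cation. The phenol oxygen attacks the CH2 terminus in the anti-Markovnikov sense, and the tertiary benzylic radical left at C3 is quenched by hydrogen-atom transfer from an enantiopure thiol. The product is (3S)-3-[3,4-dimethoxy-5-(methoxymethoxy)phenyl]-6,7-dimethoxychroman A8, the same structure as chroman 18.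
- For: very short and atom-economical. A9 needs no stereochemistry, and A8 is two steps from the target. In step economy this alternative beats the chosen route.
- Against: hydrogen-atom transfer from a chiral thiol to a planar tertiary benzylic radical is not a reaction from which high enantioselectivity can be counted on. The phenol O–H and the thiol regenerated in achiral form are competing donors. Both arenes of A9, ring A above all, are easier to oxidise than the alkene, so the photocatalyst would form arene radical cations first.
- Comparison: the chosen route places its risk in bond construction (the benzannulation), where failure is visible and repairable, and not in the enantiopurity of the only stereocentre.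

Key step: step 8

Assumption: the (S)-BINAP–rhodium catalyst of step 3 is taken to attack furan-2(5H)-one from the same face as it attacks cyclic enones and six-membered unsaturated lactones, which leads to the (S)-lactone 5; if correlation at 5 shows otherwise, the (R)-ligand is used with no other change.

## Route

Step 1
Reactants: 1 2,3-dimethoxyphenol
Product: 2 1,2-dimethoxy-3-(methoxymethoxy)benzene
Conditions: NaH, MOMCl, THF, 0 °C → rt
Reagents that add atoms: chloromethyl methyl ether (MOMCl), COCCl
Why: Williamson-type O-alkylation of the sodium phenoxide; the acetal survives all basic, reductive and organometallic steps that follow and is removed by acid only at the end.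

Step 2
Reactants: 2 1,2-dimethoxy-3-(methoxymethoxy)benzene
Product: 3 2-[3,4-dimethoxy-5-(methoxymethoxy)phenyl]-4,4,5,5-tetramethyl-1,3,2-dioxaborolane
Conditions: B2pin2 (1.0 equiv), [Ir(OMe)(cod)]2 (1.5 mol %), 4,4'-di-tert-butyl-2,2'-bipyridine (3 mol %), THF, 80 °C
Reagents that add atoms: bis(pinacolato)diboron (B2pin2), CC1(C)OB(OC1(C)C)B1OC(C)(C)C(C)(C)O1
Why: Iridium-catalysed C–H borylation is governed by sterics and avoids C–H bonds ortho to a substituent; in this 1,2,3-trisubstituted benzene only C5 qualifies, so boron should enter meta to the protected hydroxyl, a position electrophilic substitution cannot reach.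

Step 3
Reactants: 3 2-[3,4-dimethoxy-5-(methoxymethoxy)phenyl]-4,4,5,5-tetramethyl-1,3,2-dioxaborolane; 4 furan-2(5H)-one
Product: 5 (4S)-4-[3,4-dimethoxy-5-(methoxymethoxy)phenyl]oxolan-2-one
Conditions: 4 (1.5 equiv), [Rh(OH)((S)-binap)]2 (2.5 mol %), dioxane/H2O 10:1, 50 °C
Reagents that add atoms: none
Why: Hayashi–Miyaura asymmetric 1,4-addition: transmetalation gives an aryl–rhodium species, the butenolide inserts and the oxa-π-allyl rhodium is protonated by water. The (S)-BINAP ligand shields one enantioface of the bound alkene and so sets the S centre, which is β to the carbonyl and cannot epimerise.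

Step 4
Reactants: 5 (4S)-4-[3,4-dimethoxy-5-(methoxymethoxy)phenyl]oxolan-2-one
Product: 6 (4S)-4-[3,4-dimethoxy-5-(methoxymethoxy)phenyl]oxolan-2-ol (both C2 epimers)
Conditions: i-Bu2AlH (1.1 equiv), CH2Cl2, −78 °C; aq. KNaC4H4O6
Reagents that add atoms: none
Why: Partial reduction of a γ-lactone; the aluminium hemiacetal is stable at low temperature and collapses to the lactol only on work-up, so over-reduction to the diol should be avoided.

Step 5
Reactants: 6 (4S)-4-[3,4-dimethoxy-5-(methoxymethoxy)phenyl]oxolan-2-ol
Product: 8 (2S)-2-[3,4-dimethoxy-5-(methoxymethoxy)phenyl]pent-4-yn-1-ol, via open-chain hydroxy aldehyde 7 (not isolated)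
Conditions: dimethyl (1-diazo-2-oxopropyl)phosphonate, K2CO3, MeOH, 0 °C → rt
Reagents that add atoms: dimethyl (1-diazo-2-oxopropyl)phosphonate (Ohira–Bestmann reagent), COP(=O)(OC)C(=[N+]=[N-])C(C)=O
Why: Seyferth–Gilbert homologation in the Ohira–Bestmann form: methanolysis frees the diazomethylphosphonate anion, which adds to the aldehyde tautomer 7; loss of phosphate and N2 gives an alkylidene carbene that rearranges by 1,2-hydrogen shift to the terminal alkyne. The stereocentre is β to the aldehyde and is not at risk under carbonate.

Step 6
Reactants: 8 (2S)-2-[3,4-dimethoxy-5-(methoxymethoxy)phenyl]pent-4-yn-1-ol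
Product: 9 tert-butyl({(2S)-2-[3,4-dimethoxy-5-(methoxymethoxy)phenyl]pent-4-yn-1-yl}oxy)dimethylsilane
Conditions: TBSCl, imidazole, DMF, rt
Reagents that add atoms: tert-butyldimethylsilyl chloride (TBSCl), CC(C)(C)[Si](C)(C)Cl
Why: Standard silylation of a primary alcohol; the silyl ether prevents the hydroxyl from trapping the ketene intermediate of the benzannulation as a lactone.

Step 7
Reactants: 10 methyl vinyl ether; 11 chromium hexacarbonyl Cr(CO)6
Product: 14 pentacarbonyl[methoxy(1-methoxyvinyl)carbene]chromium, via 1-methoxyvinyllithium 12 (not isolated), via lithium acylchromate 13 (not isolated)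
Conditions: t-BuLi, THF, −78 → 0 °C; Cr(CO)6, Et2O, 0 °C → rt; Me3OBF4, CH2Cl2, 0 °C
Reagents that add atoms: trimethyloxonium tetrafluoroborate (Me3OBF4), C[O+](C)C.F[B-](F)(F)F
Why: Fischer carbene synthesis: α-lithiation of the enol ether gives 12, which adds to a carbonyl ligand of 11 to give acyl chromate 13, and the hard oxonium salt methylates it on oxygen. The same sequence is the standard entry to α-alkoxyalkenyl carbene complexes from lithiated cyclic enol ethers; the complex would be kept cold under argon and used promptly.

Step 8
Reactants: 9 tert-butyl({(2S)-2-[3,4-dimethoxy-5-(methoxymethoxy)phenyl]pent-4-yn-1-yl}oxy)dimethylsilane; 14 pentacarbonyl[methoxy(1-methoxyvinyl)carbene]chromium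
Product: 16 2-{(2S)-3-[(tert-butyldimethylsilyl)oxy]-2-[3,4-dimethoxy-5-(methoxymethoxy)phenyl]propyl}-4,5-dimethoxyphenol, via tricarbonylchromium arene complex 15 (not isolated)
Conditions: 14 (1.5 equiv), THF (0.05 M), 50 °C, Ar; then air, daylight, rt
Reagents that add atoms: none
Why: Thermal loss of one cis carbonyl ligand from 14 lets the alkyne of 9 coordinate and insert into the Cr=C bond, joining the unsubstituted alkyne carbon to the former carbene carbon (C5–C6); migratory insertion of a carbonyl ligand then gives a chromium-bound dienylketene (C4a–C8a). Ring A closes by thermal six-electron electrocyclisation of this ketene onto the methylene carbon of the 1-methoxyvinyl unit (C8–C8a), and the cyclohexadienone tautomerises to the arene-bound phenol 15, from which air removes the Cr(CO)3 fragment. The closest known reaction type is the Dötz benzannulation of α-alkoxyalkenyl Fischer carbene complexes of zerovalent chromium (those made from lithiated cyclic enol ethers) with terminal alkynes. No stereocentre is formed; the existing one is homopropargylic, is never bound to the metal and should pass through unchanged. The selectivity required is that of alkyne insertion: the substituted alkyne carbon must end up next to the carbonyl-derived carbon so that the side chain sits ortho to the new hydroxyl, and the difference in size between hydrogen and the branched alkyl group on the two alkyne carbons secures this. The step also needs phenol formation to win over cyclisation without carbonyl insertion, which alkenyl (as opposed to aryl) carbene complexes in THF favour, and it needs the ketene not to be intercepted, which the silyl ether ensures.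

Step 9
Reactants: 16 2-{(2S)-3-[(tert-butyldimethylsilyl)oxy]-2-[3,4-dimethoxy-5-(methoxymethoxy)phenyl]propyl}-4,5-dimethoxyphenol
Product: 17 2-{(2S)-2-[3,4-dimethoxy-5-(methoxymethoxy)phenyl]-3-hydroxypropyl}-4,5-dimethoxyphenol
Conditions: Bu4NF, AcOH (1:1), THF, 0 °C → rt, Ar
Reagents that add atoms: none
Why: Fluoride cleaves the Si–O bond; buffering with acetic acid and exclusion of air keep the electron-rich phenol from being oxidised as its phenoxide, and the acetal on ring B is untouched.

Step 10
Reactants: 17 2-{(2S)-2-[3,4-dimethoxy-5-(methoxymethoxy)phenyl]-3-hydroxypropyl}-4,5-dimethoxyphenol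
Product: 18 (3S)-3-[3,4-dimethoxy-5-(methoxymethoxy)phenyl]-6,7-dimethoxy-3,4-dihydro-2H-chromene
Conditions: PPh3, DIAD, THF (0.02 M), 0 °C → rt
Reagents that add atoms: none
Why: Intramolecular Mitsunobu etherification: the primary alcohol is activated as its alkoxyphosphonium ion and displaced by the phenoxide (6-exo-tet), forming O1–C2. The reacting carbon is C2, so C3 is not involved and keeps its configuration.

Step 11
Reactants: 18 (3S)-3-[3,4-dimethoxy-5-(methoxymethoxy)phenyl]-6,7-dimethoxy-3,4-dihydro-2H-chromene
Product: 19 5-[(3S)-6,7-dimethoxy-3,4-dihydro-2H-chromen-3-yl]-2,3-dimethoxyphenol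
Conditions: HCl (3 M aq.), MeOH, 45 °C, Ar
Reagents that add atoms: none
Why: Acid-catalysed transacetalisation of the aryl methoxymethyl ether to methanol; the methyl ethers and the chroman ether are stable under these conditions.

Step 12
Reactants: 19 5-[(3S)-6,7-dimethoxy-3,4-dihydro-2H-chromen-3-yl]-2,3-dimethoxyphenol
Product: 20 5-[(3S)-6,7-dimethoxy-3,4-dihydro-2H-chromen-3-yl]-2,3-dimethoxycyclohexa-2,5-diene-1,4-dione
Conditions: (KSO3)2NO (2.5 equiv), KH2PO4 buffer (pH 6), acetone/H2O, 0 °C → rt
Reagents that add atoms: potassium nitrosodisulfonate (KSO3)2NO, [K+].[K+].[O-]S(=O)(=O)N([O])S(=O)(=O)[O-]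
Why: Teuber oxidation: the nitroxyl radical abstracts the phenolic hydrogen, a second equivalent couples at the free para carbon and loss of imidodisulfonate gives the para-quinone. Ring A has no free hydroxyl and should not react, and the buffered, near-neutral medium protects the C3–H bond next to the new quinone.

## Compound list

1 | 2,3-dimethoxyphenol | COc1cccc(O)c1OC | starting material
2 | 1,2-dimethoxy-3-(methoxymethoxy)benzene | COCOc1cccc(OC)c1OC | intermediate
3 | 2-[3,4-dimethoxy-5-(methoxymethoxy)phenyl]-4,4,5,5-tetramethyl-1,3,2-dioxaborolane | COCOc1cc(cc(OC)c1OC)B1OC(C)(C)C(C)(C)O1 | intermediate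
4 | furan-2(5H)-one | O=C1OCC=C1 | starting material
5 | (4S)-4-[3,4-dimethoxy-5-(methoxymethoxy)phenyl]oxolan-2-one | O=C1C[C@H](CO1)c1cc(OC)c(OC)c(OCOC)c1 | intermediate
6 | (4S)-4-[3,4-dimethoxy-5-(methoxymethoxy)phenyl]oxolan-2-ol (both C2 epimers) | OC1C[C@H](CO1)c1cc(OC)c(OC)c(OCOC)c1 | intermediate
7 | (3S)-3-[3,4-dimethoxy-5-(methoxymethoxy)phenyl]-4-hydroxybutanal | O=CC[C@H](CO)c1cc(OC)c(OC)c(OCOC)c1 | intermediate (not isolated)
8 | (2S)-2-[3,4-dimethoxy-5-(methoxymethoxy)phenyl]pent-4-yn-1-ol | C#CC[C@H](CO)c1cc(OC)c(OC)c(OCOC)c1 | intermediate
9 | tert-butyl({(2S)-2-[3,4-dimethoxy-5-(methoxymethoxy)phenyl]pent-4-yn-1-yl}oxy)dimethylsilane | C#CC[C@H](CO[Si](C)(C)C(C)(C)C)c1cc(OC)c(OC)c(OCOC)c1 | intermediate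
10 | methyl vinyl ether | COC=C | starting material
11 | chromium hexacarbonyl Cr(CO)6 | [Cr].[C-]#[O+].[C-]#[O+].[C-]#[O+].[C-]#[O+].[C-]#[O+].[C-]#[O+] | starting material
12 | 1-methoxyvinyllithium | [Li]C(=C)OC | intermediate (not isolated)
13 | lithium pentacarbonyl(2-methoxyprop-2-enoyl)chromate | [Li+].[O-]C(C(OC)=C)=[Cr](=C=O)(=C=O)(=C=O)(=C=O)=C=O | intermediate (not isolated)
14 | pentacarbonyl[methoxy(1-methoxyvinyl)carbene]chromium | COC(C(OC)=C)=[Cr](=C=O)(=C=O)(=C=O)(=C=O)=C=O | intermediate
15 | tricarbonyl(η6-arene)chromium complex of phenol 16 (metal on ring A) | COCOc1cc(cc(OC)c1OC)[C@@H](CO[Si](C)(C)C(C)(C)C)Cc1cc(OC)c(OC)cc1O.[Cr].[C-]#[O+].[C-]#[O+].[C-]#[O+] | intermediate (not isolated)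
16 | 2-{(2S)-3-[(tert-butyldimethylsilyl)oxy]-2-[3,4-dimethoxy-5-(methoxymethoxy)phenyl]propyl}-4,5-dimethoxyphenol | COCOc1cc(cc(OC)c1OC)[C@@H](CO[Si](C)(C)C(C)(C)C)Cc1cc(OC)c(OC)cc1O | intermediate
17 | 2-{(2S)-2-[3,4-dimethoxy-5-(methoxymethoxy)phenyl]-3-hydroxypropyl}-4,5-dimethoxyphenol | COCOc1cc(cc(OC)c1OC)[C@@H](CO)Cc1cc(OC)c(OC)cc1O | intermediate
18 | (3S)-3-[3,4-dimethoxy-5-(methoxymethoxy)phenyl]-6,7-dimethoxy-3,4-dihydro-2H-chromene | COCOc1cc(cc(OC)c1OC)[C@H]1COc2cc(OC)c(OC)cc2C1 | intermediate
19 | 5-[(3S)-6,7-dimethoxy-3,4-dihydro-2H-chromen-3-yl]-2,3-dimethoxyphenol | COc1cc(cc(O)c1OC)[C@H]1COc2cc(OC)c(OC)cc2C1 | intermediate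
20 | 5-[(3S)-6,7-dimethoxy-3,4-dihydro-2H-chromen-3-yl]-2,3-dimethoxycyclohexa-2,5-diene-1,4-dione | COC1=C(OC)C(=O)C([C@H]2COc3cc(OC)c(OC)cc3C2)=CC1=O | target

## Step count and least certain steps

Total step count: 12.
Longest linear sequence: 11 steps (steps 1 to 6 and 8 to 12, from 1); step 7 is a one-step side branch.

**Least certain: step 8 (key step, together with the supply of its carbene partner from step 7).**
- What may go wrong: complex 14 is an electron-rich alkenylcarbene with an unhindered terminal alkene, and this exact complex has no direct precedent. It may polymerise or decompose thermally before the alkyne inserts. After insertion, incorporation of a second alkyne or cyclisation without carbonyl insertion may divert material. During demetallation, over-oxidation of the new para-methoxyphenol may occur.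
- Fallback (sets out from boronate 3, returns at chroman 18; replaces steps 3 to 10): ring A is taken from a commercial arene instead of being built. Boronate 3 is coupled with ethyl bromoacetate (Pd(OAc)2, P(o-tol)3, K3PO4, THF/H2O) to give ethyl 2-[3,4-dimethoxy-5-(methoxymethoxy)phenyl]acetate F1. This is saponified (LiOH) to 2-[3,4-dimethoxy-5-(methoxymethoxy)phenyl]acetic acid F2. The acid is converted through its pivalic mixed anhydride and lithiated (S)-4-benzyl-2-oxazolidinone into (4S)-4-benzyl-3-{2-[3,4-dimethoxy-5-(methoxymethoxy)phenyl]acetyl}-1,3-oxazolidin-2-one F3. The sodium Z-enolate (NaN(SiMe3)2, THF, −78 °C) is alkylated with commercial 2-bromo-4,5-dimethoxybenzyl bromide, anti to the benzyl group of the auxiliary, to give (4S)-4-benzyl-3-{(2S)-3-(2-bromo-4,5-dimethoxyphenyl)-2-[3,4-dimethoxy-5-(methoxymethoxy)phenyl]propanoyl}-1,3-oxazolidin-2-one F4. LiBH4 reduction gives (2S)-3-(2-bromo-4,5-dimethoxyphenyl)-2-[3,4-dimethoxy-5-(methoxymethoxy)phenyl]propan-1-ol F5. Intramolecular palladium-catalysed C–O coupling (Pd(OAc)2, 2-(di-tert-butylphosphino)-1,1'-binaphthyl, Cs2CO3, toluene, 80 °C) closes O1–C8a and gives 18.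

**Least certain: step 3.**
- What may go wrong: transmetalation of the pinacol ester to rhodium may be slow, so that protodeboronation back to 2 outruns addition. The pinacol ester can be cleaved to the boronic acid beforehand, but this remedy only changes the conditions. The face selectivity on the small, flat butenolide may be lower than on six-membered acceptors. Some lactone may hydrolyse.
- Fallback (sets out from boronate 3, returns at alkynol 8; replaces steps 3 to 5): imide F3 is made as described for step 8 (through F1 and F2). Its sodium enolate is alkylated with propargyl bromide to give (4S)-4-benzyl-3-{(2S)-2-[3,4-dimethoxy-5-(methoxymethoxy)phenyl]pent-4-ynoyl}-1,3-oxazolidin-2-one F6. LiBH4 (Et2O, MeOH, 0 °C) removes the auxiliary reductively and gives 8. The α-aryl centre of F6 is acidic, so the reduction would be run cold and without delay.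

**Least certain: step 12.**
- What may go wrong: the para carbon is flanked on both sides, so radical coupling at the free ortho carbon, leading towards an ortho-quinone, may compete. Prolonged exposure may degrade ring A oxidatively. A drift to basic pH would racemise C3 through quinone methide tautomerism.
- Fallback (sets out from phenol 19, returns at 20): the para oxygen is introduced through nitrogen. Azo coupling of the phenoxide of 19 with 4-diazoniobenzenesulfonate (aq. NaOH, 0 °C), an electrophile too weak to touch the ether rings, gives sodium 4-[(E)-{6-[(3S)-6,7-dimethoxy-3,4-dihydro-2H-chromen-3-yl]-4-hydroxy-2,3-dimethoxyphenyl}diazenyl]benzenesulfonate F7. Na2S2O4 reduces it to 4-amino-5-[(3S)-6,7-dimethoxy-3,4-dihydro-2H-chromen-3-yl]-2,3-dimethoxyphenol F8. FeCl3 in dilute HCl oxidises the aminophenol to the quinone imine, which hydrolyses in the acidic medium to 20.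

**Least certain: step 5.**
- What may go wrong: the lactol holds little free aldehyde at equilibrium, so addition of the diazophosphonate anion may be slower than its decomposition in methanol, leaving the conversion incomplete.
- Fallback (sets out from lactol 6, returns at alkynol 8): Wittig chloromethylenation of 6 with the ylide from (chloromethyl)triphenylphosphonium chloride and KOt-Bu (THF, 0 °C) gives (2S)-5-chloro-2-[3,4-dimethoxy-5-(methoxymethoxy)phenyl]pent-4-en-1-ol F9 as an E/Z mixture. Dehydrochlorination with n-BuLi (3 equiv, THF, −78 → 0 °C) gives 8.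

## Further compounds

F1 | step 8 | ethyl 2-[3,4-dimethoxy-5-(methoxymethoxy)phenyl]acetate | CCOC(=O)Cc1cc(OC)c(OC)c(OCOC)c1
F2 | step 8 | 2-[3,4-dimethoxy-5-(methoxymethoxy)phenyl]acetic acid | OC(=O)Cc1cc(OC)c(OC)c(OCOC)c1
F3 | step 8 | (4S)-4-benzyl-3-{2-[3,4-dimethoxy-5-(methoxymethoxy)phenyl]acetyl}-1,3-oxazolidin-2-one | O=C(Cc1cc(OC)c(OC)c(OCOC)c1)N1[C@@H](Cc2ccccc2)COC1=O
F4 | step 8 | (4S)-4-benzyl-3-{(2S)-3-(2-bromo-4,5-dimethoxyphenyl)-2-[3,4-dimethoxy-5-(methoxymethoxy)phenyl]propanoyl}-1,3-oxazolidin-2-one | COCOc1cc(cc(OC)c1OC)[C@@H](C(=O)N1[C@@H](Cc2ccccc2)COC1=O)Cc1cc(OC)c(OC)cc1Br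
F5 | step 8 | (2S)-3-(2-bromo-4,5-dimethoxyphenyl)-2-[3,4-dimethoxy-5-(methoxymethoxy)phenyl]propan-1-ol | COCOc1cc(cc(OC)c1OC)[C@@H](CO)Cc1cc(OC)c(OC)cc1Br
F6 | step 3 | (4S)-4-benzyl-3-{(2S)-2-[3,4-dimethoxy-5-(methoxymethoxy)phenyl]pent-4-ynoyl}-1,3-oxazolidin-2-one | C#CC[C@H](C(=O)N1[C@@H](Cc2ccccc2)COC1=O)c1cc(OC)c(OC)c(OCOC)c1
F7 | step 12 | sodium 4-[(E)-{6-[(3S)-6,7-dimethoxy-3,4-dihydro-2H-chromen-3-yl]-4-hydroxy-2,3-dimethoxyphenyl}diazenyl]benzenesulfonate | COc1c(OC)c(O)cc([C@H]2COc3cc(OC)c(OC)cc3C2)c1/N=N/c1ccc(cc1)S(=O)(=O)[O-].[Na+]
F8 | step 12 | 4-amino-5-[(3S)-6,7-dimethoxy-3,4-dihydro-2H-chromen-3-yl]-2,3-dimethoxyphenol | COc1c(OC)c(O)cc([C@H]2COc3cc(OC)c(OC)cc3C2)c1N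
F9 | step 5 | (2S)-5-chloro-2-[3,4-dimethoxy-5-(methoxymethoxy)phenyl]pent-4-en-1-ol (E/Z mixture) | ClC=CC[C@H](CO)c1cc(OC)c(OC)c(OCOC)c1
A1 | alternative 1 | cis-8-hydroxy-2,3,9,10-tetramethoxypterocarpan | COc1cc2OC[C@@H]3c4cc(O)c(OC)c(OC)c4O[C@@H]3c2cc1OC
A2 | alternative 1 | 6,7-dimethoxy-2H-chromene | COc1cc2C=CCOc2cc1OC
A3 | alternative 1 | 2,3-dimethoxy-1,4-benzoquinone | COC1=C(OC)C(=O)C=CC1=O
A4 | alternative 1 | 2-[(3S)-6,7-dimethoxy-3,4-dihydro-2H-chromen-3-yl]-5,6-dimethoxybenzene-1,4-diol | COc1c(OC)c(O)c(cc1O)[C@H]1COc2cc(OC)c(OC)cc2C1
A5 | alternative 2 | benzyl N-[trans-3-(3-benzyloxy-4,5-dimethoxyphenyl)-6,7-dimethoxychroman-2-yl]carbamate | COc1cc(cc(OCc2ccccc2)c1OC)[C@@H]1Cc2cc(OC)c(OC)cc2O[C@H]1NC(=O)OCc1ccccc1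
A6 | alternative 2 | 2-(hydroxymethyl)-4,5-dimethoxyphenol | COc1cc(O)c(CO)cc1OC
A7 | alternative 2 | benzyl N-[(E)-2-(3-benzyloxy-4,5-dimethoxyphenyl)ethenyl]carbamate | COc1cc(/C=C/NC(=O)OCc2ccccc2)cc(OCc2ccccc2)c1OC
A8 | alternative 3 | (3S)-3-[3,4-dimethoxy-5-(methoxymethoxy)phenyl]-6,7-dimethoxychroman | COCOc1cc(cc(OC)c1OC)[C@H]1COc2cc(OC)c(OC)cc2C1
A9 | alternative 3 | 2-{2-[3,4-dimethoxy-5-(methoxymethoxy)phenyl]prop-2-en-1-yl}-4,5-dimethoxyphenol | C=C(Cc1cc(OC)c(OC)cc1O)c1cc(OC)c(OC)c(OCOC)c1
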